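**Retrosynthetic overview**
- The last bond made is the benzylic palmitate C–O on ring A. Before that come removal of three MOM groups and O-methylation of a ring B benzoic acid.
- The strategy rests on ring B, where the diaryl ether oxygen (C6), the ester carbon (C1) and the hydroxyl (C2) sit on three adjacent ring carbons. C1 and C6 are treated as the two carbons of a benzyne that carries oxygen at C2.
- The C6–O and C1–CO2 bonds are cut together. This leaves 3-(methoxymethoxy)-5-methylbenzyne, the ring A phenoxide and carbon dioxide.
- The aryne precursor comes from orcinol by directed metalation between its two oxygens. The ring A phenol comes from 2-hydroxy-5-methoxybenzaldehyde, with its C1 oxygen held as an allyl ether until both other hydroxyls are MOM-protected.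
- No ring is formed. Rings A and B are both purchased arenes and are joined in the key step.

Key step: step 11

Remark: the target has no stereocentre and no stereogenic double bond, and the acyl chain is read as unbranched hexadecanoyl. Orcinol is used anhydrous.

**Step 1**
Reactants: 1 orcinol
Product: 2 3-(methoxymethoxy)-5-methylphenol
Conditions: NaH (1.0 equiv), DMF, 0 °C; MOMCl (1.0 equiv), 0 °C → rt
Reagents that add atoms: chloromethyl methyl ether, COCCl
Why: Williamson-type O-alkylation of the monosodium salt of a diol with two equivalent hydroxyls, so only the degree of alkylation needs sorting out, and the bis-ether and unreacted diol should be separable by chromatography and recyclable.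

**Step 2**
Reactants: 2 3-(methoxymethoxy)-5-methylphenol
Product: 3 3-(methoxymethoxy)-5-methylphenyl N-isopropylcarbamate
Conditions: i-PrNCO, Et3N (cat.), CH2Cl2, rt
Reagents that add atoms: isopropyl isocyanate, CC(C)N=C=O
Why: Base-catalysed addition of a phenol to an isocyanate (carbamoylation) installs a strong ortho-directing group that can later be removed under mild base.

**Step 3**
Reactants: 3 3-(methoxymethoxy)-5-methylphenyl N-isopropylcarbamate
Product: 7 3-(methoxymethoxy)-5-methyl-2-(trimethylsilyl)phenyl N-isopropylcarbamate, via N-TBS carbamate 4 (not isolated), via C2 aryllithium 5 (not isolated), via N-TBS C2-TMS carbamate 6 (not isolated)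
Conditions: TBSOTf, TMEDA, Et2O, 0 °C → rt; n-BuLi (2.2 equiv), TMEDA, −78 °C; TMSCl, −78 °C → rt; cold 10% aq citric acid (brief)
Reagents that add atoms: chlorotrimethylsilane, C[Si](C)(C)Cl; TBSOTf, CC(C)(C)[Si](C)(C)OS(=O)(=O)C(F)(F)F (silyl group only in 4–6); n-butyllithium, [Li]CCCC (lithium only in 5)
Why: Directed ortho-metalation, in which in situ N-silylation masks the N–H, the carbamate and the MOM ether jointly direct n-BuLi to the C–H between them, TMSCl traps the aryllithium, and the labile N–Si bond is hydrolysed under an acid work-up mild enough to spare the MOM ether and the electron-rich aryl–silicon bond.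

**Step 4**
Reactants: 7 3-(methoxymethoxy)-5-methyl-2-(trimethylsilyl)phenyl N-isopropylcarbamate
Product: 9 3-(methoxymethoxy)-5-methyl-2-(trimethylsilyl)phenyl trifluoromethanesulfonate, via 2-silylphenol 8 (not isolated)
Conditions: DBU, Et2NH, MeCN, 40 °C; then PhNTf2, rt
Reagents that add atoms: N-phenylbis(trifluoromethanesulfonimide), O=S(=O)(N(c1ccccc1)S(=O)(=O)C(F)(F)F)C(F)(F)F
Why: E1cB cleavage of the secondary carbamate, with Et2NH scavenging the expelled isocyanate, frees the phenoxide, which is O-sulfonylated in the same pot without acid that could cause protodesilylation.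

**Step 5**
Reactants: 10 2-hydroxy-5-methoxybenzaldehyde
Product: 11 3-bromo-2-hydroxy-5-methoxybenzaldehyde
Conditions: Br2, NaOAc, AcOH, rt
Reagents that add atoms: bromine, BrBr
Why: Electrophilic aromatic bromination governed by the free hydroxyl, whose para position carries the methoxy group and whose other ortho position carries the formyl group, so bromine should enter at C3.

**Step 6**
Reactants: 11 3-bromo-2-hydroxy-5-methoxybenzaldehyde
Product: 12 2-(allyloxy)-3-bromo-5-methoxybenzaldehyde
Conditions: allyl bromide, K2CO3, DMF, 50 °C
Reagents that add atoms: allyl bromide, C=CCBr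
Why: Williamson ether synthesis masks the oxygen that will become the diaryl ether oxygen, and allyl is preferred to benzyl because the later benzylic MOM ether would itself be at risk under hydrogenolysis.

**Step 7**
Reactants: 12 2-(allyloxy)-3-bromo-5-methoxybenzaldehyde
Product: 13 [2-(allyloxy)-3-bromo-5-methoxyphenyl]methanol
Conditions: NaBH4, MeOH, 0 °C
Reagents that add atoms: none
Why: Borohydride reduction of an aryl aldehyde leaves the aryl bromide and the allyl ether untouched.

**Step 8**
Reactants: 13 [2-(allyloxy)-3-bromo-5-methoxyphenyl]methanol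
Product: 16 2-(allyloxy)-3-(hydroxymethyl)-5-methoxyphenol, via O,C-dilithio species 14 (not isolated), via lithium aryltrimethoxyborate 15 (not isolated)
Conditions: n-BuLi (2.2 equiv), THF, −78 °C; B(OMe)3, −78 °C → rt; AcOH, 30% aq H2O2, 0 °C → rt
Reagents that add atoms: hydrogen peroxide, OO; n-butyllithium, [Li]CCCC (lithium only in 14 and 15); trimethyl borate, COB(OC)OC (boron only in 15)
Why: O-deprotonation followed by bromine–lithium exchange, borylation and oxidative 1,2-aryl migration (aryl boronate oxidation) replaces bromine by hydroxyl, and at −78 °C the exchange is much faster than any reaction of the allyl ether.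

**Step 9**
Reactants: 16 2-(allyloxy)-3-(hydroxymethyl)-5-methoxyphenol
Product: 17 2-(allyloxy)-5-methoxy-1-(methoxymethoxy)-3-[(methoxymethoxy)methyl]benzene
Conditions: NaH (2.5 equiv), MOMCl (2.5 equiv), THF–DMF, 0 °C → rt
Reagents that add atoms: chloromethyl methyl ether, COCCl
Why: Double Williamson-type O-alkylation protects the phenol and the primary benzylic alcohol in one operation, and no selectivity is needed because the third oxygen is already allylated.

**Step 10**
Reactants: 17 2-(allyloxy)-5-methoxy-1-(methoxymethoxy)-3-[(methoxymethoxy)methyl]benzene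
Product: 18 4-methoxy-2-(methoxymethoxy)-6-[(methoxymethoxy)methyl]phenol
Conditions: Pd(PPh3)4 (5 mol %), morpholine, THF, rt
Reagents that add atoms: none
Why: In this Tsuji–Trost-type deallylation, zerovalent palladium ionises the allyl aryl ether, morpholine takes up the allyl fragment, and both MOM acetals and the benzylic C–O bond are inert.

**Step 11**
Reactants: 18 4-methoxy-2-(methoxymethoxy)-6-[(methoxymethoxy)methyl]phenol; 9 3-(methoxymethoxy)-5-methyl-2-(trimethylsilyl)phenyl trifluoromethanesulfonate
Product: 23 2-{4-methoxy-2-(methoxymethoxy)-6-[(methoxymethoxy)methyl]phenoxy}-6-(methoxymethoxy)-4-methylbenzoic acid, via potassium phenoxide 19 (not isolated), via 3-(methoxymethoxy)-5-methylbenzyne 20 (not isolated), via arylpotassium 21 (not isolated), via potassium carboxylate 22 (not isolated)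
Conditions: 18 (1.5 equiv), KH, THF, 0 °C; CO2 (1 atm), KF, 18-crown-6, then 9 (1.0 equiv, slow addition), THF, 0 °C → rt; cold 0.5 M aq HCl to pH 4
Reagents that add atoms: carbon dioxide, O=C=O; potassium hydride, [KH] (potassium only in 19, 21 and 22)
Why: Proposed new method: fluoride attacks the silicon of 9 and triflate departs (1,2-elimination) to give aryne 20, whose triple bond (the future ring B C1 and C6) is distorted by the inductively withdrawing C2 OMOM group so that C6, the carbon away from oxygen, is the more electrophilic end. The crown-activated phenoxide 19 adds through oxygen at C6 (C6–O bond) and leaves the charge at C1 in arylpotassium 21, in the ring plane between two C–O bonds that stabilise it inductively. Because 19 is preformed with KH (H2 escapes), the solvent is THF rather than acetonitrile and every hydroxyl is masked, nothing more acidic than an ether C–H is present, so 21 should be intercepted by dissolved CO2 (C1–CO2 bond) to give carboxylate 22. The closest known reaction types are the KF/18-crown-6 three-component coupling of arynes with amines and CO2 to give anthranilic acids and the fluoride-mediated O-arylation of phenols by 2-silylaryl triflates, and what is new is pairing an anionic oxygen nucleophile with CO2. Reversible carbonate formation between 19 and CO2 is expected to be only a resting state, as carbamate formation is in the amine case, because the free phenoxide is by far the better nucleophile. No ring closes and no stereocentre forms; the only selectivity required is the regiochemistry of addition, which the C2 oxygen substituent secures, while C-arylation of 19 is blocked by its 2,4,6-substitution and further arylation of 22 is limited by the excess of 19 and the slow addition of 9.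

**Step 12**
Reactants: 23 2-{4-methoxy-2-(methoxymethoxy)-6-[(methoxymethoxy)methyl]phenoxy}-6-(methoxymethoxy)-4-methylbenzoic acid
Product: 24 methyl 2-{4-methoxy-2-(methoxymethoxy)-6-[(methoxymethoxy)methyl]phenoxy}-6-(methoxymethoxy)-4-methylbenzoate
Conditions: MeI, K2CO3, DMF, rt
Reagents that add atoms: iodomethane, CI
Why: SN2 O-alkylation of the carboxylate forms the bond at the methyl carbon, so the two ortho substituents that would block a Fischer esterification do not matter.

**Step 13**
Reactants: 24 methyl 2-{4-methoxy-2-(methoxymethoxy)-6-[(methoxymethoxy)methyl]phenoxy}-6-(methoxymethoxy)-4-methylbenzoate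
Product: 25 methyl 2-hydroxy-6-[2-hydroxy-6-(hydroxymethyl)-4-methoxyphenoxy]-4-methylbenzoate
Conditions: 1.25 M HCl in MeOH, 40 °C
Reagents that add atoms: none
Why: Acid-catalysed acetal methanolysis removes all three MOM groups and traps the formaldehyde unit as its dimethyl acetal, ester exchange in methanol is degenerate, and the benzylic position has both strong donors meta to it, so it should resist solvolysis.

**Step 14**
Reactants: 25 methyl 2-hydroxy-6-[2-hydroxy-6-(hydroxymethyl)-4-methoxyphenoxy]-4-methylbenzoate; 26 palmitic acid
Product: 27 Betaethrin E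
Conditions: PPh3, DIAD, THF, 0 °C → rt
Reagents that add atoms: none
Why: In this Mitsunobu esterification only the aliphatic hydroxyl is activated as an oxyphosphonium ion and only the carboxylic acid, far more acidic than either phenol, is deprotonated to act as nucleophile, and since the ring A phenol is meta to the CH2OH no quinone methide can form.

**Compound list**
1 | orcinol (5-methylbenzene-1,3-diol) | Cc1cc(O)cc(O)c1 | starting material
2 | 3-(methoxymethoxy)-5-methylphenol | COCOc1cc(C)cc(O)c1 | intermediate
3 | 3-(methoxymethoxy)-5-methylphenyl N-isopropylcarbamate | COCOc1cc(C)cc(OC(=O)NC(C)C)c1 | intermediate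
4 | 3-(methoxymethoxy)-5-methylphenyl N-(tert-butyldimethylsilyl)-N-isopropylcarbamate (not isolated) | COCOc1cc(C)cc(OC(=O)N(C(C)C)[Si](C)(C)C(C)(C)C)c1 | intermediate
5 | 2-lithio derivative of 4 (not isolated) | COCOc1cc(C)cc(OC(=O)N(C(C)C)[Si](C)(C)C(C)(C)C)c1[Li] | intermediate
6 | 3-(methoxymethoxy)-5-methyl-2-(trimethylsilyl)phenyl N-(tert-butyldimethylsilyl)-N-isopropylcarbamate (not isolated) | COCOc1cc(C)cc(OC(=O)N(C(C)C)[Si](C)(C)C(C)(C)C)c1[Si](C)(C)C | intermediate
7 | 3-(methoxymethoxy)-5-methyl-2-(trimethylsilyl)phenyl N-isopropylcarbamate | COCOc1cc(C)cc(OC(=O)NC(C)C)c1[Si](C)(C)C | intermediate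
8 | 3-(methoxymethoxy)-5-methyl-2-(trimethylsilyl)phenol (not isolated) | COCOc1cc(C)cc(O)c1[Si](C)(C)C | intermediate
9 | 3-(methoxymethoxy)-5-methyl-2-(trimethylsilyl)phenyl trifluoromethanesulfonate | Cc1cc(OCOC)c([Si](C)(C)C)c(OS(=O)(=O)C(F)(F)F)c1 | intermediate
10 | 2-hydroxy-5-methoxybenzaldehyde | COc1ccc(O)c(C=O)c1 | starting material
11 | 3-bromo-2-hydroxy-5-methoxybenzaldehyde | COc1cc(Br)c(O)c(C=O)c1 | intermediate
12 | 2-(allyloxy)-3-bromo-5-methoxybenzaldehyde | C=CCOc1c(Br)cc(OC)cc1C=O | intermediate
13 | [2-(allyloxy)-3-bromo-5-methoxyphenyl]methanol | C=CCOc1c(Br)cc(OC)cc1CO | intermediate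
14 | lithium [2-(allyloxy)-3-lithio-5-methoxyphenyl]methanolate (not isolated) | [Li]OCc1cc(OC)cc([Li])c1OCC=C | intermediate
15 | lithium aryl(trimethoxy)borate derived from 14 (not isolated) | [Li+].[Li]OCc1cc(OC)cc([B-](OC)(OC)OC)c1OCC=C | intermediate
16 | 2-(allyloxy)-3-(hydroxymethyl)-5-methoxyphenol | C=CCOc1c(O)cc(OC)cc1CO | intermediate
17 | 2-(allyloxy)-5-methoxy-1-(methoxymethoxy)-3-[(methoxymethoxy)methyl]benzene | C=CCOc1c(OCOC)cc(OC)cc1COCOC | intermediate
18 | 4-methoxy-2-(methoxymethoxy)-6-[(methoxymethoxy)methyl]phenol | COCOCc1cc(OC)cc(OCOC)c1O | intermediate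
19 | potassium 4-methoxy-2-(methoxymethoxy)-6-[(methoxymethoxy)methyl]phenoxide (not isolated) | [K+].[O-]c1c(COCOC)cc(OC)cc1OCOC | intermediate
20 | 3-(methoxymethoxy)-5-methylbenzyne (not isolated) | COCOC1=CC(C)=CC#C1 | intermediate
21 | arylpotassium from addition of 19 to 20, with the charge on the ring B carbon between the aryloxy and OMOM carbons (not isolated) | [K+].COCOCc1cc(OC)cc(OCOC)c1Oc1cc(C)cc(OCOC)[c-]1 | intermediate
22 | potassium salt of 23 (not isolated) | [K+].COCOCc1cc(OC)cc(OCOC)c1Oc1cc(C)cc(OCOC)c1C(=O)[O-] | intermediate
23 | 2-{4-methoxy-2-(methoxymethoxy)-6-[(methoxymethoxy)methyl]phenoxy}-6-(methoxymethoxy)-4-methylbenzoic acid | COCOCc1cc(OC)cc(OCOC)c1Oc1cc(C)cc(OCOC)c1C(=O)O | intermediate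
24 | methyl 2-{4-methoxy-2-(methoxymethoxy)-6-[(methoxymethoxy)methyl]phenoxy}-6-(methoxymethoxy)-4-methylbenzoate | COCOCc1cc(OC)cc(OCOC)c1Oc1cc(C)cc(OCOC)c1C(=O)OC | intermediate
25 | methyl 2-hydroxy-6-[2-hydroxy-6-(hydroxymethyl)-4-methoxyphenoxy]-4-methylbenzoate | OCc1cc(OC)cc(O)c1Oc1cc(C)cc(O)c1C(=O)OC | intermediate
26 | palmitic acid (hexadecanoic acid) | CCCCCCCCCCCCCCCC(=O)O | starting material
27 | Betaethrin E, methyl 2-hydroxy-6-{2-hydroxy-4-methoxy-6-[(palmitoyloxy)methyl]phenoxy}-4-methylbenzoate | CCCCCCCCCCCCCCCC(=O)OCc1cc(OC)cc(O)c1Oc1cc(C)cc(O)c1C(=O)OC | target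

**Totals**
- Total step count: 14.
- Longest linear sequence: 10 (steps 5–14). The ring B branch (steps 1–4) joins at step 11.

**Steps most likely to fail**

1. **Step 11.**
   - What may go wrong:
     - The aryl anion may pick up a proton before it meets CO2, from traces of water, from the crown ether, or from the nearby benzylic and acetal C–H bonds.
     - The phenoxide may be held as its carbonate and add through the carbonate oxygen, followed by acyl transfer.
     - The carboxylate may be arylated by a second aryne.
   - Fallback (known chemistry, sets out from 18 and returns at 23):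
     - Commercial 3-fluoro-5-methylphenol F1 is protected (NaH, MOMCl) as 1-fluoro-3-(methoxymethoxy)-5-methylbenzene F2.
     - F2 is lithiated between fluorine and the MOM ether (n-BuLi, THF, −78 °C) and formylated with DMF to give 2-fluoro-6-(methoxymethoxy)-4-methylbenzaldehyde F3.
     - Phenol 18 displaces the fluoride ortho to the aldehyde by SNAr (K2CO3, DMF, 100 °C). This gives 2-{4-methoxy-2-(methoxymethoxy)-6-[(methoxymethoxy)methyl]phenoxy}-6-(methoxymethoxy)-4-methylbenzaldehyde F4.
     - Pinnick oxidation (NaClO2, NaH2PO4, 2-methyl-2-butene, t-BuOH–H2O) converts F4 into 23.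

2. **Step 14.**
   - What may go wrong:
     - The activated benzylic carbon may alkylate the ring A phenol of a second molecule (ether oligomerisation).
     - Displacement may be slow next to the bulky aryloxy group.
   - Fallback (sets out from 25 and returns at 27):
     - Exhaustive acylation with excess palmitoyl chloride (pyridine, DMAP, CH2Cl2) gives methyl 4-methyl-2-(palmitoyloxy)-6-{4-methoxy-2-(palmitoyloxy)-6-[(palmitoyloxy)methyl]phenoxy}benzoate F5.
     - The two activated aryl esters are then removed selectively by aminolysis with pyrrolidine (THF, 0 °C → rt). The alkyl palmitate and the hindered methyl benzoate do not react, and 27 is left.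

3. **Step 8.**
   - What may go wrong:
     - The aryllithium may be quenched by a proton or alkylated by butyl bromide before borylation.
     - It may cyclise onto the allyl group on warming.
     - Excess borate may bind the alkoxide and the mixture become heterogeneous.
   - Fallback (sets out from 11 and returns at 17, replacing steps 6–9):
     - Copper-mediated hydroxylation of 11 (aq NaOH, Cu powder, reflux, N2) gives 2,3-dihydroxy-5-methoxybenzaldehyde F6.
     - The dianion of F6 (NaH, 2.2 equiv, DMSO) reacts with one equivalent of MOMCl at the more basic, non-chelated C3 oxide. This gives 2-hydroxy-5-methoxy-3-(methoxymethoxy)benzaldehyde F7.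
     - Allylation (allyl bromide, K2CO3, DMF) gives 2-(allyloxy)-5-methoxy-3-(methoxymethoxy)benzaldehyde F8.
     - NaBH4 reduction gives [2-(allyloxy)-5-methoxy-3-(methoxymethoxy)phenyl]methanol F9.
     - NaH/MOMCl converts F9 into 17.

**Further compounds**
F1 | step 11 | 3-fluoro-5-methylphenol (commercial) | Cc1cc(O)cc(F)c1
F2 | step 11 | 1-fluoro-3-(methoxymethoxy)-5-methylbenzene | COCOc1cc(C)cc(F)c1
F3 | step 11 | 2-fluoro-6-(methoxymethoxy)-4-methylbenzaldehyde | COCOc1cc(C)cc(F)c1C=O
F4 | step 11 | 2-{4-methoxy-2-(methoxymethoxy)-6-[(methoxymethoxy)methyl]phenoxy}-6-(methoxymethoxy)-4-methylbenzaldehyde | COCOCc1cc(OC)cc(OCOC)c1Oc1cc(C)cc(OCOC)c1C=O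
F5 | step 14 | methyl 4-methyl-2-(palmitoyloxy)-6-{4-methoxy-2-(palmitoyloxy)-6-[(palmitoyloxy)methyl]phenoxy}benzoate | CCCCCCCCCCCCCCCC(=O)OCc1cc(OC)cc(OC(=O)CCCCCCCCCCCCCCC)c1Oc1cc(C)cc(OC(=O)CCCCCCCCCCCCCCC)c1C(=O)OC
F6 | step 8 | 2,3-dihydroxy-5-methoxybenzaldehyde | COc1cc(O)c(O)c(C=O)c1
F7 | step 8 | 2-hydroxy-5-methoxy-3-(methoxymethoxy)benzaldehyde | COCOc1cc(OC)cc(C=O)c1O
F8 | step 8 | 2-(allyloxy)-5-methoxy-3-(methoxymethoxy)benzaldehyde | C=CCOc1c(OCOC)cc(OC)cc1C=O
F9 | step 8 | [2-(allyloxy)-5-methoxy-3-(methoxymethoxy)phenyl]methanol | C=CCOc1c(OCOC)cc(OC)cc1CO
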